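**Retrosynthetic overview**

- Feature: the target is a tridepside, ring A (2,3,4-trimethoxy-6-methylbenzoyl) – ring B – ring C (terminal acid). In rings B and C the hydroxyl carbon C2 is ortho to the carbonyl-bearing C1, whose other ortho carbon C6 carries CH3; in ring A, C1 is flanked by C2–OMe and C6–CH3. Each of the two inner carbonyls therefore has exactly one free ortho C–H, and the ring-A carbonyl has none.
- Both C2–O bonds are formed last, in one Ru(II)-catalysed, ester-directed ortho C–H oxygenation of the bis-deoxy tridepside (step 8). Ru(II) carboxylate catalysis is chosen because ester carbonyls are weak donors and this is the system in which ester direction is established.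
- The terminal carboxyl is carried through that step as its 4-nitrobenzyl ester. Both sites are then ester-directed, no aroyl trifluoroacetate can form in TFA/TFAA (it would acylate ring A at C5), and the orsellinic acid unit is not exposed to hot acid, where it would decarboxylate. The acid is released at the end by neutral hydrogenolysis.
- The bis-deoxy tridepside is cut at its two aryl ester C(=O)–O bonds and assembled A→B→C from 2,3,4-trimethoxy-6-methylbenzoic acid and two units of 4-hydroxy-2-methylbenzoic acid (temporary benzyl ester on B).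
- The ring-A acid comes from 3,4,5-trimethoxytoluene by formylation and oxidation. No ring is formed; all three benzene rings are bought.

Key step: step 8

Remark on the chemistry: the target has no stereogenic centre or axis, so the route needs no stereocontrol.

**Route**

Step 1
Reactants: 1 3,4,5-trimethoxytoluene
Product: 3 2,3,4-trimethoxy-6-methylbenzaldehyde, via aryl iminium chloride 2 (not isolated)
Conditions: POCl3, DMF, 0 °C to 80 °C; then H2O
Reagents that add atoms: N,N-dimethylformamide, CN(C)C=O; water, O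
Why: Vilsmeier–Haack formylation, in which the chloroiminium ion attacks one of the two equivalent free ring positions (ortho to CH3 and OMe, para to OMe), so a single regioisomer should form and the iminium salt is hydrolysed on work-up.

Step 2
Reactants: 3 2,3,4-trimethoxy-6-methylbenzaldehyde
Product: 4 2,3,4-trimethoxy-6-methylbenzoic acid
Conditions: NaClO2, NaH2PO4, 2-methyl-2-butene, t-BuOH/H2O, rt
Reagents that add atoms: sodium chlorite, [Na+].[O-]Cl=O
Why: Pinnick oxidation converts the hindered, non-enolisable aryl aldehyde into the acid, and the alkene scavenges HOCl so that the electron-rich C5–H of the ring should not be chlorinated.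

Step 3
Reactants: 5 4-hydroxy-2-methylbenzoic acid
Product: 6 benzyl 4-hydroxy-2-methylbenzoate
Conditions: BnBr (1.0 equiv), KHCO3, DMF, rt to 40 °C
Reagents that add atoms: benzyl bromide, BrCc1ccccc1
Why: SN2 O-alkylation of the carboxylate, since bicarbonate deprotonates the acid but not the phenol, which should stay free.

Step 4
Reactants: 4 2,3,4-trimethoxy-6-methylbenzoic acid; 6 benzyl 4-hydroxy-2-methylbenzoate
Product: 8 benzyl 2-methyl-4-[(2,3,4-trimethoxy-6-methylbenzoyl)oxy]benzoate, via aroyl chloride 7 (not isolated)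
Conditions: (COCl)2, DMF (cat.), CH2Cl2, 0 °C to rt, evaporate; then 6, Et3N, DMAP (cat.), CH2Cl2, 0 °C to 40 °C
Reagents that add atoms: none
Why: Acid chloride formation followed by DMAP-catalysed O-acylation (nucleophilic acyl substitution) of the only nucleophile in 6, its phenol; the acid has no free hydroxyl and no α-hydrogen, so the activated species should be clean.

Step 5
Reactants: 8 benzyl 2-methyl-4-[(2,3,4-trimethoxy-6-methylbenzoyl)oxy]benzoate
Product: 9 2-methyl-4-[(2,3,4-trimethoxy-6-methylbenzoyl)oxy]benzoic acid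
Conditions: H2 (1 atm), 10% Pd/C, EtOAc, rt
Reagents that add atoms: none
Why: Catalytic hydrogenolysis cleaves the benzylic C–O bond of the benzyl ester, while the aryl ester and the methyl ethers are inert under these neutral conditions.

Step 6
Reactants: 5 4-hydroxy-2-methylbenzoic acid
Product: 10 4-nitrobenzyl 4-hydroxy-2-methylbenzoate
Conditions: 4-nitrobenzyl bromide (1.0 equiv), KHCO3, DMF, rt
Reagents that add atoms: 4-nitrobenzyl bromide, O=[N+]([O-])c1ccc(CBr)cc1
Why: Chemoselective SN2 alkylation of the carboxylate as in step 3, giving an ester that is stable to hot trifluoroacetic acid and to oxidants.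

Step 7
Reactants: 9 2-methyl-4-[(2,3,4-trimethoxy-6-methylbenzoyl)oxy]benzoic acid; 10 4-nitrobenzyl 4-hydroxy-2-methylbenzoate
Product: 12 4-nitrobenzyl 2-methyl-4-({2-methyl-4-[(2,3,4-trimethoxy-6-methylbenzoyl)oxy]benzoyl}oxy)benzoate, via aroyl chloride 11 (not isolated)
Conditions: (COCl)2, DMF (cat.), CH2Cl2, 0 °C to rt, evaporate; then 10, Et3N, DMAP (cat.), CH2Cl2, 0 °C to rt
Reagents that add atoms: none
Why: The same acid chloride/DMAP O-acylation; acid 9 has only one ortho substituent and should acylate readily, and the existing A–B ester is shielded by its two ortho substituents.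

Step 8
Reactants: 12 4-nitrobenzyl 2-methyl-4-({2-methyl-4-[(2,3,4-trimethoxy-6-methylbenzoyl)oxy]benzoyl}oxy)benzoate
Product: 14 4-nitrobenzyl 2-hydroxy-6-methyl-4-({2-hydroxy-6-methyl-4-[(2,3,4-trimethoxy-6-methylbenzoyl)oxy]benzoyl}oxy)benzoate, via bis(trifluoroacetate) 13 (not isolated)
Conditions: [RuCl2(p-cymene)]2 (5 mol %), K2S2O8 (3 equiv), TFA/TFAA, 80 °C, sealed tube; then THF/H2O, rt
Reagents that add atoms: trifluoroacetic acid, OC(=O)C(F)(F)F
Why: In TFA/TFAA the precatalyst becomes a cationic Ru(II) trifluoroacetate that binds the ester carbonyl oxygen of ring C (4-nitrobenzyl ester) and of ring B (aryl ester) and undergoes carboxylate-assisted cycloruthenation at the single free ortho C–H (C2) of each ring to give five-membered ruthenacycles; persulfate oxidises these to Ru(IV), C–O reductive elimination delivers the aryl trifluoroacetates 13, and wet THF hydrolyses them to the phenols without base. The reaction type is the known Ru(II)-catalysed ester-directed ortho C–H hydroxylation of benzoates in TFA/TFAA, required here at two ester carbonyls of one substrate. No ring is closed and no stereocentre is formed. Site selectivity is needed for C2–H of rings B and C over all other aryl C–H bonds and is secured by the substrate: C6 of each ring carries CH3, so each carbonyl can direct only once; the ring-A carbonyl has OMe and CH3 on both ortho carbons; ring A C5–H is meta to its carbonyl and out of reach of any director; and metalation of a phenoxy ring would need a less favoured six-membered metallacycle. Chemoselectivity towards the trimethoxy ring A and the new phenols is sought through the acyl deactivation of ring A, in-situ O-trifluoroacetylation of each new phenol, and the esterified ring-C carboxyl, which excludes a mixed anhydride and decarboxylation.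

Step 9
Reactants: 14 4-nitrobenzyl 2-hydroxy-6-methyl-4-({2-hydroxy-6-methyl-4-[(2,3,4-trimethoxy-6-methylbenzoyl)oxy]benzoyl}oxy)benzoate
Product: 15 2-hydroxy-6-methyl-4-({2-hydroxy-6-methyl-4-[(2,3,4-trimethoxy-6-methylbenzoyl)oxy]benzoyl}oxy)benzoic acid (target)
Conditions: H2 (1 atm), 10% Pd/C, EtOAc/THF, rt; then wash with dilute aq. HCl
Reagents that add atoms: none
Why: Catalytic hydrogenation reduces the nitro group and the resulting 4-aminobenzyl ester is cleaved by hydrogenolysis at room temperature under neutral conditions, which should leave the two aryl ester links intact and avoid decarboxylation of the orsellinic acid unit.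

**Compound list**

1 | 3,4,5-trimethoxytoluene | Cc1cc(OC)c(OC)c(OC)c1 | starting material
2 | N,N-dimethyl(2,3,4-trimethoxy-6-methylphenyl)methaniminium chloride | COc1cc(C)c(C=[N+](C)C)c(OC)c1OC.[Cl-] | intermediate
3 | 2,3,4-trimethoxy-6-methylbenzaldehyde | COc1cc(C)c(C=O)c(OC)c1OC | intermediate
4 | 2,3,4-trimethoxy-6-methylbenzoic acid | COc1cc(C)c(C(=O)O)c(OC)c1OC | intermediate
5 | 4-hydroxy-2-methylbenzoic acid | Cc1cc(O)ccc1C(=O)O | starting material
6 | benzyl 4-hydroxy-2-methylbenzoate | Cc1cc(O)ccc1C(=O)OCc1ccccc1 | intermediate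
7 | 2,3,4-trimethoxy-6-methylbenzoyl chloride | COc1cc(C)c(C(=O)Cl)c(OC)c1OC | intermediate
8 | benzyl 2-methyl-4-[(2,3,4-trimethoxy-6-methylbenzoyl)oxy]benzoate | COc1cc(C)c(C(=O)Oc2ccc(C(=O)OCc3ccccc3)c(C)c2)c(OC)c1OC | intermediate
9 | 2-methyl-4-[(2,3,4-trimethoxy-6-methylbenzoyl)oxy]benzoic acid | COc1cc(C)c(C(=O)Oc2ccc(C(=O)O)c(C)c2)c(OC)c1OC | intermediate
10 | 4-nitrobenzyl 4-hydroxy-2-methylbenzoate | Cc1cc(O)ccc1C(=O)OCc1ccc([N+](=O)[O-])cc1 | intermediate
11 | 2-methyl-4-[(2,3,4-trimethoxy-6-methylbenzoyl)oxy]benzoyl chloride | COc1cc(C)c(C(=O)Oc2ccc(C(=O)Cl)c(C)c2)c(OC)c1OC | intermediate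
12 | 4-nitrobenzyl 2-methyl-4-({2-methyl-4-[(2,3,4-trimethoxy-6-methylbenzoyl)oxy]benzoyl}oxy)benzoate (bis-deoxy tridepside, 4-nitrobenzyl ester) | COc1cc(C)c(C(=O)Oc2ccc(C(=O)Oc3ccc(C(=O)OCc4ccc([N+](=O)[O-])cc4)c(C)c3)c(C)c2)c(OC)c1OC | intermediate
13 | 4-nitrobenzyl 2-methyl-6-(trifluoroacetoxy)-4-({2-methyl-6-(trifluoroacetoxy)-4-[(2,3,4-trimethoxy-6-methylbenzoyl)oxy]benzoyl}oxy)benzoate | COc1cc(C)c(C(=O)Oc2cc(C)c(C(=O)Oc3cc(C)c(C(=O)OCc4ccc([N+](=O)[O-])cc4)c(OC(=O)C(F)(F)F)c3)c(OC(=O)C(F)(F)F)c2)c(OC)c1OC | intermediate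
14 | 4-nitrobenzyl 2-hydroxy-6-methyl-4-({2-hydroxy-6-methyl-4-[(2,3,4-trimethoxy-6-methylbenzoyl)oxy]benzoyl}oxy)benzoate | COc1cc(C)c(C(=O)Oc2cc(C)c(C(=O)Oc3cc(C)c(C(=O)OCc4ccc([N+](=O)[O-])cc4)c(O)c3)c(O)c2)c(OC)c1OC | intermediate
15 | 2-hydroxy-6-methyl-4-({2-hydroxy-6-methyl-4-[(2,3,4-trimethoxy-6-methylbenzoyl)oxy]benzoyl}oxy)benzoic acid | COc1cc(C)c(C(=O)Oc2cc(C)c(C(=O)Oc3cc(C)c(C(=O)O)c(O)c3)c(O)c2)c(OC)c1OC | target

**Step count**

Total steps: 9. Longest linear sequence: 7 (steps 1, 2, 4, 5, 7, 8, 9).

**Steps most likely to fail**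

Step 8. Three processes may defeat the double oxygenation:
- The aryl ester carbonyl of ring B is a weaker donor than the alkyl ester of ring C, so the reaction may stall after the first C–O bond.
- Persulfate may oxidise the trimethoxy ring A by single-electron transfer.
- Hot trifluoroacetic acid may cleave an aryl ester link by acidolysis.

The fallback brings the phenolic oxygens in with the building blocks and uses known depside chemistry. It sets out from acid 4 and comes back to the route at target 15. Commercial orsellinic acid would be benzylated at the carboxylate (BnBr, KHCO3, DMF) to benzyl 2,4-dihydroxy-6-methylbenzoate F1. Its 4-OH, the only hydroxyl not hydrogen-bonded to the ester carbonyl, would be acylated with chloride 7 (Et3N, DMAP, CH2Cl2) to give benzyl 2-hydroxy-6-methyl-4-[(2,3,4-trimethoxy-6-methylbenzoyl)oxy]benzoate F2. Hydrogenolysis (H2, Pd/C, EtOAc) should give 2-hydroxy-6-methyl-4-[(2,3,4-trimethoxy-6-methylbenzoyl)oxy]benzoic acid F3. Condensation of F3 with a second portion of F1 (DCC, toluene, rt), again at the free 4-OH, should give the benzyl ester of the target F4, and a last hydrogenolysis would deliver 15.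

Step 4. Addition–elimination at the aroyl chloride flanked by OMe and CH3 may be slow, so that hydrolysis or incomplete conversion competes. The fallback builds the ester carbonyl by carbonylation instead of acyl transfer; it sets out from 1 and comes back at 8. Bromination of 1 (NBS, MeCN, rt) at the only free ring position should give 1-bromo-2,3,4-trimethoxy-6-methylbenzene F5. Palladium-catalysed aryloxycarbonylation of F5 with phenol 6 (Pd(OAc)2, Xantphos, Et3N, CO 1 atm, toluene, 100 °C) would then give 8 directly.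

Step 9. The aniline formed during reduction of the nitro group may attack the activated aryl ester links, or the 4-aminobenzyl ester may fragment incompletely. The fallback uses a terminal ester that is cleaved reductively without releasing a nucleophile; it sets out from 5 and 9 and comes back at 15.
- Acid 5 would be esterified with 2,2,2-trichloroethanol (TsOH, toluene, Dean–Stark) to 2,2,2-trichloroethyl 4-hydroxy-2-methylbenzoate F6.
- Acylation of F6 with chloride 11 (from 9 as in step 7) should give the trichloroethyl ester of the bis-deoxy tridepside F7.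
- The conditions of step 8 would convert F7, through its bis(trifluoroacetate) F8, into the trichloroethyl ester of the target F9.
- Zinc dust in AcOH/THF at rt would then release 15.

**Further compounds**

F1 | step 8 | benzyl 2,4-dihydroxy-6-methylbenzoate | Cc1cc(O)cc(O)c1C(=O)OCc1ccccc1
F2 | step 8 | benzyl 2-hydroxy-6-methyl-4-[(2,3,4-trimethoxy-6-methylbenzoyl)oxy]benzoate | COc1cc(C)c(C(=O)Oc2cc(C)c(C(=O)OCc3ccccc3)c(O)c2)c(OC)c1OC
F3 | step 8 | 2-hydroxy-6-methyl-4-[(2,3,4-trimethoxy-6-methylbenzoyl)oxy]benzoic acid | COc1cc(C)c(C(=O)Oc2cc(C)c(C(=O)O)c(O)c2)c(OC)c1OC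
F4 | step 8 | benzyl 2-hydroxy-6-methyl-4-({2-hydroxy-6-methyl-4-[(2,3,4-trimethoxy-6-methylbenzoyl)oxy]benzoyl}oxy)benzoate | COc1cc(C)c(C(=O)Oc2cc(C)c(C(=O)Oc3cc(C)c(C(=O)OCc4ccccc4)c(O)c3)c(O)c2)c(OC)c1OC
F5 | step 4 | 1-bromo-2,3,4-trimethoxy-6-methylbenzene | COc1cc(C)c(Br)c(OC)c1OC
F6 | step 9 | 2,2,2-trichloroethyl 4-hydroxy-2-methylbenzoate | Cc1cc(O)ccc1C(=O)OCC(Cl)(Cl)Cl
F7 | step 9 | 2,2,2-trichloroethyl 2-methyl-4-({2-methyl-4-[(2,3,4-trimethoxy-6-methylbenzoyl)oxy]benzoyl}oxy)benzoate | COc1cc(C)c(C(=O)Oc2ccc(C(=O)Oc3ccc(C(=O)OCC(Cl)(Cl)Cl)c(C)c3)c(C)c2)c(OC)c1OC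
F8 | step 9 | 2,2,2-trichloroethyl 2-methyl-6-(trifluoroacetoxy)-4-({2-methyl-6-(trifluoroacetoxy)-4-[(2,3,4-trimethoxy-6-methylbenzoyl)oxy]benzoyl}oxy)benzoate | COc1cc(C)c(C(=O)Oc2cc(C)c(C(=O)Oc3cc(C)c(C(=O)OCC(Cl)(Cl)Cl)c(OC(=O)C(F)(F)F)c3)c(OC(=O)C(F)(F)F)c2)c(OC)c1OC
F9 | step 9 | 2,2,2-trichloroethyl 2-hydroxy-6-methyl-4-({2-hydroxy-6-methyl-4-[(2,3,4-trimethoxy-6-methylbenzoyl)oxy]benzoyl}oxy)benzoate | COc1cc(C)c(C(=O)Oc2cc(C)c(C(=O)Oc3cc(C)c(C(=O)OCC(Cl)(Cl)Cl)c(O)c3)c(O)c2)c(OC)c1OC
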